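Target 17 ← benzoylation of O7 and of O5, with O6 held back in an O6/O7 silylene ← triol 11 ← tris-TBS diene 10 (ring numbering C1(C7H2O)=C2–C3=C4–C5(O)–C6(O)).
Diene 10 ← bis-Wittig annulation across C3=C4 and C1=C2: the C2–C3 unit comes from Ph3P+CH2CH2P+Ph3 (6), the rest from keto-aldehyde 5.
Feature: ring atoms C4–C5–C6–C1 plus exocyclic C7 form an unbranched five-carbon chain, sp2 at C4 and C1, with the trans (threo) 5,6-diol between them. This is a silylated D-threo-pentos-4-ulose with the D-tartrate-type threo diol, and it maps onto C1–C5 of D-arabinose.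
Keto-aldehyde 5 ← double oxidation of 1,4-diol 4 ← reduction ← per-silylation of D-arabinono-1,4-lactone 1; C5 and C6 come from C2 and C3 of the sugar and no new stereocentre is made.
Ring order: the single carbocycle is closed once, in step 4.

Key step: step 4

Remark: D-arabinono-1,4-lactone (1) is taken as a catalogue compound (it is the bromine-water oxidation product of D-arabinose). It supplies C7 as well as the threo diol, so no diazoketone homologation and no ester reduction next to a ketone is needed.

Step 1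
Reactants: 1 D-arabinono-1,4-lactone; 2 tert-butyldimethylsilyl chloride
Product: 3 2,3,5-tri-O-(tert-butyldimethylsilyl)-D-arabinono-1,4-lactone
Conditions: TBSCl (3.6 equiv), imidazole (7 equiv), DMAP (cat.), DMF, rt → 45 °C
Reagents that add atoms: tert-butyldimethylsilyl chloride, CC(C)(C)[Si](C)(C)Cl
Why: Imidazole-promoted silyl ether formation on all three hydroxyls; the lactone keeps O4 masked, so exactly O2, O3 and O5 (later O5, O6 and O7 of the ring) are protected and no stereocentre is touched.

Step 2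
Reactants: 3 2,3,5-tri-O-(tert-butyldimethylsilyl)-D-arabinono-1,4-lactone
Product: 4 2,3,5-tri-O-(tert-butyldimethylsilyl)-D-arabinitol
Conditions: LiBH4 (2.5 equiv), THF, 0 °C → rt; aq. NH4Cl
Reagents that add atoms: none
Why: Borohydride reduction of the lactone to the 1,4-diol via the lactol; lithium alkoxyborates in THF at 0 °C should not trigger O→O silyl migration, and the stereocentres are untouched.

Step 3
Reactants: 4 2,3,5-tri-O-(tert-butyldimethylsilyl)-D-arabinitol
Product: 5 (2S,3S)-2,3,5-tris[(tert-butyldimethylsilyl)oxy]-4-oxopentanal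
Conditions: (COCl)2 (4 equiv), DMSO (8 equiv), CH2Cl2, −78 °C; Et3N (10 equiv), −78 → −20 °C; cold pH 7 buffer; used crude
Reagents that add atoms: none
Why: Double Swern oxidation: both hydroxyls are activated as alkoxysulfonium ions before base is added, so primary and secondary alcohol are oxidised together to the 1,4-keto-aldehyde without passing through the lactol (the former C4 stereocentre of the sugar is removed on purpose).

Step 4
Reactants: 5 (2S,3S)-2,3,5-tris[(tert-butyldimethylsilyl)oxy]-4-oxopentanal; 6 ethane-1,2-diylbis(triphenylphosphonium) dibromide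
Product: 10 (5R,6R)-5,6-bis[(tert-butyldimethylsilyl)oxy]-1-{[(tert-butyldimethylsilyl)oxy]methyl}cyclohexa-1,3-diene, via phosphonio ylide 7 (not isolated), via Z-allylphosphonium bromide 8 (not isolated), via allylic ylide 9 (not isolated)
Conditions: 6 (1.1 equiv), KHMDS (1.05 equiv), THF, −78 → 0 °C; 5 added slowly, −78 → −20 °C; KHMDS (1.05 equiv), −78 °C → rt; 0.02 M
Reagents that add atoms: ethane-1,2-diylbis(triphenylphosphonium) dibromide, [Br-].[Br-].c1ccc(cc1)[P+](CC[P+](c1ccccc1)(c1ccccc1)c1ccccc1)(c1ccccc1)c1ccccc1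
Why: Bis-Wittig annulation: one equivalent of KHMDS turns 6 into the β-phosphonio ylide 7, which as a non-stabilised, lithium-free ylide should olefinate the aldehyde of 5 at −78 °C much faster than the hindered ketone and with Z selectivity, forming C3=C4 and leaving allylic phosphonium salt 8. The second equivalent of base removes an allylic proton next to phosphorus in 8 (more acidic than either ketone α-position) to give allylic ylide 9, whose α-carbon C2 adds to the C1 ketone in a 6-exo-trig closure; the oxaphosphetane then loses Ph3PO to form C1=C2, so the cyclohexa-1,3-diene appears directly at the diene oxidation level with no elimination step that could aromatise. The closest known reaction type is the bis-Wittig annulation of 1,4-dicarbonyl compounds with ethane-1,2-diylbis(triphenylphosphonium) salts to cyclohexa-1,3-dienes and arenes. No stereocentre is created; C5 and C6 are carried over from C2 and C3 of the sugar, and their integrity rests on the absence of free amide base in the first stage, on the preference for deprotonation at the phosphorus-activated carbon in the second, and on low temperature. The step needs aldehyde-before-ketone chemoselectivity (secured by the reactivity gap) and a cis C3=C4 bond (secured by salt-free conditions; E material can reach the ketone only if it isomerises within the delocalised ylide 9). γ-Attack of 9 would require a four-membered ring and is excluded, and high dilution with slow addition should keep 9 from olefinating a second molecule of 5.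

Step 5
Reactants: 10 (5R,6R)-5,6-bis[(tert-butyldimethylsilyl)oxy]-1-{[(tert-butyldimethylsilyl)oxy]methyl}cyclohexa-1,3-diene
Product: 11 (1R,2R)-3-(hydroxymethyl)cyclohexa-3,5-diene-1,2-diol
Conditions: TBAF (3.5 equiv), THF, 0 °C → rt; evaporation, direct SiO2 chromatography (EtOAc/MeOH)
Reagents that add atoms: none
Why: Fluoride-mediated silyl ether cleavage under non-acidic conditions that the acid-sensitive dihydrodiol diene should tolerate; isolation is non-aqueous because the triol is water soluble.

Step 6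
Reactants: 11 (1R,2R)-3-(hydroxymethyl)cyclohexa-3,5-diene-1,2-diol; 12 di-tert-butylsilyl bis(trifluoromethanesulfonate)
Product: 13 (8R,8aR)-2,2-di-tert-butyl-8,8a-dihydro-4H-1,3,2-benzodioxasilin-8-ol (O6/O7 silylene, 5-OH free)
Conditions: tBu2Si(OTf)2 (1.05 equiv), 2,6-lutidine (3 equiv), DMF, −40 → 0 °C
Reagents that add atoms: di-tert-butylsilyl bis(trifluoromethanesulfonate), CC(C)(C)[Si](OS(=O)(=O)C(F)(F)F)(OS(=O)(=O)C(F)(F)F)C(C)(C)C
Why: Cyclic silylene formation: the bis-triflate silylates the primary O7 first and can then close only onto O6 through a six-membered 1,3,2-dioxasilinane, a trans-fused five-membered ring across O5/O6 being strained, so 5-OH stays free.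

Step 7
Reactants: 13 (8R,8aR)-2,2-di-tert-butyl-8,8a-dihydro-4H-1,3,2-benzodioxasilin-8-ol; 14 benzoyl chloride
Product: 15 (8R,8aR)-2,2-di-tert-butyl-8,8a-dihydro-4H-1,3,2-benzodioxasilin-8-yl benzoate
Conditions: BzCl (1.5 equiv), pyridine, DMAP (cat.), CH2Cl2, 0 °C → rt
Reagents that add atoms: benzoyl chloride, O=C(Cl)c1ccccc1
Why: DMAP-catalysed esterification of the only free hydroxyl (O5); the silylene and the diene are inert to these conditions.

Step 8
Reactants: 15 (8R,8aR)-2,2-di-tert-butyl-8,8a-dihydro-4H-1,3,2-benzodioxasilin-8-yl benzoate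
Product: 16 (1R,6R)-6-hydroxy-5-(hydroxymethyl)cyclohexa-2,4-dien-1-yl benzoate
Conditions: HF·pyridine, pyridine/THF, 0 °C
Reagents that add atoms: none
Why: Fluoride cleavage of the silylene in a buffered, mildly acidic medium, in which base-catalysed benzoyl migration from O5 to O6 and ester cleavage are not expected.

Step 9
Reactants: 16 (1R,6R)-6-hydroxy-5-(hydroxymethyl)cyclohexa-2,4-dien-1-yl benzoate; 14 benzoyl chloride
Product: 17 [(5R,6R)-5-(benzoyloxy)-6-hydroxycyclohexa-1,3-dien-1-yl]methyl benzoate (target)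
Conditions: BzCl (1.05 equiv), 2,4,6-collidine, CH2Cl2, −78 → −30 °C
Reagents that add atoms: benzoyl chloride, O=C(Cl)c1ccccc1
Why: Chemoselective acylation of the primary allylic hydroxyl with a weak, hindered base at low temperature; the secondary 6-OH sits between the C5 benzoate and the substituted C1 and should react much more slowly.

Compound list
1 | D-arabinono-1,4-lactone, (3S,4S,5R)-3,4-dihydroxy-5-(hydroxymethyl)oxolan-2-one | O=C1[C@@H](O)[C@H](O)[C@@H](CO)O1 | starting material
2 | tert-butyldimethylsilyl chloride | CC(C)(C)[Si](C)(C)Cl | starting material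
3 | 2,3,5-tri-O-(tert-butyldimethylsilyl)-D-arabinono-1,4-lactone | O=C1[C@@H](O[Si](C)(C)C(C)(C)C)[C@H](O[Si](C)(C)C(C)(C)C)[C@@H](CO[Si](C)(C)C(C)(C)C)O1 | intermediate
4 | 2,3,5-tri-O-(tert-butyldimethylsilyl)-D-arabinitol (free 1-OH and 4-OH) | OC[C@@H](O[Si](C)(C)C(C)(C)C)[C@H](O[Si](C)(C)C(C)(C)C)[C@H](O)CO[Si](C)(C)C(C)(C)C | intermediate
5 | (2S,3S)-2,3,5-tris[(tert-butyldimethylsilyl)oxy]-4-oxopentanal | O=C[C@@H](O[Si](C)(C)C(C)(C)C)[C@H](O[Si](C)(C)C(C)(C)C)C(=O)CO[Si](C)(C)C(C)(C)C | intermediate
6 | ethane-1,2-diylbis(triphenylphosphonium) dibromide | [Br-].[Br-].c1ccc(cc1)[P+](CC[P+](c1ccccc1)(c1ccccc1)c1ccccc1)(c1ccccc1)c1ccccc1 | starting material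
7 | triphenyl[2-(triphenyl-λ5-phosphanylidene)ethyl]phosphonium bromide (β-phosphonio ylide) | [Br-].c1ccc(cc1)P(=CC[P+](c1ccccc1)(c1ccccc1)c1ccccc1)(c1ccccc1)c1ccccc1 | intermediate
8 | [(2Z,4R,5S)-4,5,7-tris[(tert-butyldimethylsilyl)oxy]-6-oxohept-2-en-1-yl]triphenylphosphonium bromide | [Br-].c1ccc(cc1)[P+](c1ccccc1)(c1ccccc1)C/C=C\[C@@H](O[Si](C)(C)C(C)(C)C)[C@H](O[Si](C)(C)C(C)(C)C)C(=O)CO[Si](C)(C)C(C)(C)C | intermediate
9 | allylic ylide of 8, (Z)-Ph3P=CH–CH=CH–CH(OTBS)–CH(OTBS)–CO–CH2OTBS | c1ccc(cc1)P(c1ccccc1)(c1ccccc1)=C/C=C\[C@@H](O[Si](C)(C)C(C)(C)C)[C@H](O[Si](C)(C)C(C)(C)C)C(=O)CO[Si](C)(C)C(C)(C)C | intermediate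
10 | (5R,6R)-5,6-bis[(tert-butyldimethylsilyl)oxy]-1-{[(tert-butyldimethylsilyl)oxy]methyl}cyclohexa-1,3-diene | CC(C)(C)[Si](C)(C)OCC1=CC=C[C@@H](O[Si](C)(C)C(C)(C)C)[C@@H]1O[Si](C)(C)C(C)(C)C | intermediate
11 | (1R,2R)-3-(hydroxymethyl)cyclohexa-3,5-diene-1,2-diol | OCC1=CC=C[C@@H](O)[C@@H]1O | intermediate
12 | di-tert-butylsilyl bis(trifluoromethanesulfonate) | CC(C)(C)[Si](OS(=O)(=O)C(F)(F)F)(OS(=O)(=O)C(F)(F)F)C(C)(C)C | starting material
13 | (8R,8aR)-2,2-di-tert-butyl-8,8a-dihydro-4H-1,3,2-benzodioxasilin-8-ol | CC(C)(C)[Si]1(OCC2=CC=C[C@@H](O)[C@@H]2O1)C(C)(C)C | intermediate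
14 | benzoyl chloride | O=C(Cl)c1ccccc1 | starting material
15 | (8R,8aR)-2,2-di-tert-butyl-8,8a-dihydro-4H-1,3,2-benzodioxasilin-8-yl benzoate | CC(C)(C)[Si]1(OCC2=CC=C[C@@H](OC(=O)c3ccccc3)[C@@H]2O1)C(C)(C)C | intermediate
16 | (1R,6R)-6-hydroxy-5-(hydroxymethyl)cyclohexa-2,4-dien-1-yl benzoate | OCC1=CC=C[C@@H](OC(=O)c2ccccc2)[C@@H]1O | intermediate
17 | [(5R,6R)-5-(benzoyloxy)-6-hydroxycyclohexa-1,3-dien-1-yl]methyl benzoate | O=C(OCC1=CC=C[C@@H](OC(=O)c2ccccc2)[C@@H]1O)c1ccccc1 | target

Total step count: 9. Longest linear sequence: 9 steps (1 → 17).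

Steps most likely to fail

Step 4. The keto-aldehyde may lose silyloxide by β-elimination or epimerise under the basic ylide before it is olefinated. The β-phosphonio ylide may fragment into vinyltriphenylphosphonium and triphenylphosphine. E-olefination would leave an allylic ylide that cannot reach the ketone, and intermolecular olefination would give oligomers. Fallback (ring closure by metathesis instead of by a second ylide): starting from 5, the aldehyde alone is converted by Stork–Zhao olefination (iodomethylenetriphenylphosphorane from (iodomethyl)triphenylphosphonium iodide and NaHMDS, THF/DMPU, −78 °C) into (3S,4R,5Z)-1,3,4-tris[(tert-butyldimethylsilyl)oxy]-6-iodohex-5-en-2-one F1. Stille coupling with tributyl(vinyl)stannane (Pd2(dba)3, AsPh3, CuI, DMF, rt) should give (3S,4R,5Z)-1,3,4-tris[(tert-butyldimethylsilyl)oxy]octa-5,7-dien-2-one F2. Wittig methylenation of the ketone (Ph3P=CH2, THF, −78 → 0 °C) gives (3Z,5R,6R)-5,6-bis[(tert-butyldimethylsilyl)oxy]-7-{[(tert-butyldimethylsilyl)oxy]methyl}octa-1,3,7-triene F3. Ring-closing metathesis of the two terminal alkenes (second-generation Grubbs catalyst, CH2Cl2, 40 °C) forms C1=C2 with loss of ethene and returns to the route at 10.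

Step 3. The hydroxy-aldehyde formed after one oxidation may close to the lactol and be oxidised back to lactone 3. The 1,4-dicarbonyl product may also undergo amine-induced β-elimination or epimerisation during warm-up and work-up. Fallback (the two carbonyls are made one at a time and the aldehyde is released last under neutral conditions): starting from 3, DIBAL-H (1.1 equiv, toluene, −78 °C) gives 2,3,5-tri-O-(tert-butyldimethylsilyl)-D-arabinofuranose F4. Wittig methylenation of the lactol (Ph3P=CH2, THF, 0 °C → rt) gives 1,2-dideoxy-3,4,6-tri-O-(tert-butyldimethylsilyl)-D-arabino-hex-1-enitol F5. Dess–Martin periodinane (NaHCO3, CH2Cl2) oxidises the free secondary hydroxyl to (3S,4R)-1,3,4-tris[(tert-butyldimethylsilyl)oxy]hex-5-en-2-one F6. Ozonolysis (O3, CH2Cl2, −78 °C; PPh3) then releases the aldehyde and returns to the route at 5, replacing steps 2 and 3.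

Step 9. Over-acylation at the secondary 6-OH, or base-promoted benzoyl migration from O5 to O6, would erode the regiochemistry. Fallback (biocatalytic steric discrimination instead of reagent control): starting from 16, immobilised Candida antarctica lipase B with vinyl benzoate in MTBE at 40 °C should transfer a benzoyl group to the primary hydroxyl only and arrive directly at 17; no compound outside the list arises (F0).

Further compounds
F1 | step 4 | (3S,4R,5Z)-1,3,4-tris[(tert-butyldimethylsilyl)oxy]-6-iodohex-5-en-2-one | I/C=C\[C@@H](O[Si](C)(C)C(C)(C)C)[C@H](O[Si](C)(C)C(C)(C)C)C(=O)CO[Si](C)(C)C(C)(C)C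
F2 | step 4 | (3S,4R,5Z)-1,3,4-tris[(tert-butyldimethylsilyl)oxy]octa-5,7-dien-2-one | C=C/C=C\[C@@H](O[Si](C)(C)C(C)(C)C)[C@H](O[Si](C)(C)C(C)(C)C)C(=O)CO[Si](C)(C)C(C)(C)C
F3 | step 4 | (3Z,5R,6R)-5,6-bis[(tert-butyldimethylsilyl)oxy]-7-{[(tert-butyldimethylsilyl)oxy]methyl}octa-1,3,7-triene | C=C/C=C\[C@@H](O[Si](C)(C)C(C)(C)C)[C@H](O[Si](C)(C)C(C)(C)C)C(=C)CO[Si](C)(C)C(C)(C)C
F4 | step 3 | 2,3,5-tri-O-(tert-butyldimethylsilyl)-D-arabinofuranose (anomeric mixture) | OC1[C@@H](O[Si](C)(C)C(C)(C)C)[C@H](O[Si](C)(C)C(C)(C)C)[C@@H](CO[Si](C)(C)C(C)(C)C)O1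
F5 | step 3 | 1,2-dideoxy-3,4,6-tri-O-(tert-butyldimethylsilyl)-D-arabino-hex-1-enitol | C=C[C@@H](O[Si](C)(C)C(C)(C)C)[C@H](O[Si](C)(C)C(C)(C)C)[C@H](O)CO[Si](C)(C)C(C)(C)C
F6 | step 3 | (3S,4R)-1,3,4-tris[(tert-butyldimethylsilyl)oxy]hex-5-en-2-one | C=C[C@@H](O[Si](C)(C)C(C)(C)C)[C@H](O[Si](C)(C)C(C)(C)C)C(=O)CO[Si](C)(C)C(C)(C)C
F0 | step 9 | none | none
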